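**Retrosynthetic overview**
- The target comes from 5,6,7-trimethoxyflavone bis(pivalate) by chelation-directed cleavage of the 5-methyl ether and then methanolysis of the two pivalates.
- Ring C is the only ring built. It is disconnected at C4–C4a, which gives a (Z)-3-aryl-3-(3,4,5-trimethoxyphenoxy)acrylic acid that closes by intramolecular Friedel–Crafts acylation. Rings A and B are bought as arenes.
- Enabling feature: ring A enters as a 3,4,5-trimethoxyphenoxy unit. Its two CH carbons ortho to O1 (future C4a and C8) are symmetry-equivalent, and each lies ortho to one OMe and para to another. Ring B is kept electron-poor as its 3',5'-bis(pivalate).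
- The O1–C2 bond comes from vinylic substitution of the (Z)-enol triflate of a tert-butyl aroylacetate by 3,4,5-trimethoxyphenoxide. The aroylacetate comes from Roskamp homologation of the ring B aldehyde.
- The ring B aldehyde comes from 2,4-bis(benzyloxy)benzaldehyde by Baeyer–Villiger oxidation, ortho-formylation, O-methylation and exchange of benzyl for pivaloyl.

Key step: step 10

Remark: the target has no stereocentre. The only stereo-element on the route is the geometry of the enol triflate and aryloxyacrylate double bond, drawn Z throughout.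

**Step 1**
Reactants: 1 2,4-bis(benzyloxy)benzaldehyde
Product: 3 2,4-bis(benzyloxy)phenol, via aryl formate 2 (not isolated)
Conditions: mCPBA, CH2Cl2, 0 °C to rt; NaHCO3 wash; crude in MeOH, K2CO3 (cat.), rt
Reagents that add atoms: mCPBA, O=C(OO)c1cccc(Cl)c1
Why: Baeyer–Villiger oxidation, in which the ring bearing ortho and para alkoxy donors migrates in the Criegee intermediate in preference to hydride, and the aryl formate is then methanolysed under conditions that leave benzyl ethers untouched.

**Step 2**
Reactants: 3 2,4-bis(benzyloxy)phenol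
Product: 4 3,5-bis(benzyloxy)-2-hydroxybenzaldehyde
Conditions: MgCl2, Et3N, (CH2O)n, MeCN, reflux; then 1 M HCl
Reagents that add atoms: formaldehyde (as paraformaldehyde), C=O
Why: Casnati–Skattebøl ortho-formylation, in which the magnesium phenoxide delivers formaldehyde only to a carbon ortho to the phenol oxygen (a single one is free) and a second formaldehyde oxidises the salicyl alkoxide by hydride transfer.

**Step 3**
Reactants: 4 3,5-bis(benzyloxy)-2-hydroxybenzaldehyde
Product: 5 3,5-bis(benzyloxy)-2-methoxybenzaldehyde
Conditions: MeI, K2CO3, DMF, rt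
Reagents that add atoms: methyl iodide, CI
Why: Williamson ether synthesis on the only free phenol, with the dipolar aprotic solvent breaking the hydrogen bond to the aldehyde.

**Step 4**
Reactants: 5 3,5-bis(benzyloxy)-2-methoxybenzaldehyde
Product: 6 3,5-dihydroxy-2-methoxybenzaldehyde
Conditions: H2 (1 atm), Pd/C, EtOAc, rt, stopped after uptake of two equivalents of H2
Reagents that add atoms: none
Why: Catalytic hydrogenolysis of aryl benzyl ethers, which in a neutral aprotic solvent should run ahead of reduction of the aromatic aldehyde.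

**Step 5**
Reactants: 6 3,5-dihydroxy-2-methoxybenzaldehyde; 7 pivaloyl chloride
Product: 8 2-methoxy-3,5-bis(pivaloyloxy)benzaldehyde
Conditions: PivCl, Et3N, DMAP (cat.), CH2Cl2, 0 °C to rt
Reagents that add atoms: pivaloyl chloride (compound 7), CC(C)(C)C(Cl)=O
Why: DMAP-catalysed O-acylation of both phenols, installing acid-stable, hindered and electron-withdrawing esters that deactivate ring B for the key step.

**Step 6**
Reactants: 8 2-methoxy-3,5-bis(pivaloyloxy)benzaldehyde; 9 tert-butyl diazoacetate
Product: 10 tert-butyl 3-[2-methoxy-3,5-bis(pivaloyloxy)phenyl]-3-oxopropanoate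
Conditions: N2CHCO2t-Bu, NbCl5 (5 mol %), CH2Cl2, rt
Reagents that add atoms: tert-butyl diazoacetate (compound 9), CC(C)(C)OC(=O)C=[N+]=[N-]
Why: Roskamp homologation, in which the diazo carbon adds to the Lewis acid-activated aldehyde and the diazonium alkoxide loses N2 with a 1,2-hydride shift, which the electron-poor ring favours over aryl migration.

**Step 7**
Reactants: 10 tert-butyl 3-[2-methoxy-3,5-bis(pivaloyloxy)phenyl]-3-oxopropanoate
Product: 11 tert-butyl (Z)-3-[2-methoxy-3,5-bis(pivaloyloxy)phenyl]-3-(trifluoromethylsulfonyloxy)acrylate (OTf cis to CO2t-Bu)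
Conditions: (CF3SO2)2O, Et3N, LiOSO2CF3, CH2Cl2, 0 °C
Reagents that add atoms: triflic anhydride, O=S(=O)(OS(=O)(=O)C(F)(F)F)C(F)(F)F
Why: O-sulfonylation of the lithium-chelated enolate of a β-keto ester, where the chelate holds both oxygens on one side and so should fix the Z enol triflate, under non-nucleophilic conditions that spare the pivalates and the tert-butyl ester.

**Step 8**
Reactants: 11 the (Z)-enol triflate; 12 3,4,5-trimethoxyphenol
Product: 13 tert-butyl (Z)-3-[2-methoxy-3,5-bis(pivaloyloxy)phenyl]-3-(3,4,5-trimethoxyphenoxy)acrylate (aryloxy cis to CO2t-Bu)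
Conditions: Cs2CO3, MeCN, 0 °C to rt
Reagents that add atoms: 3,4,5-trimethoxyphenol (compound 12), COc1cc(O)cc(OC)c1OC
Why: Nucleophilic vinylic substitution by addition–elimination, in which the phenoxide adds to the β-carbon activated by the ester and the triflyloxy group and the ester enolate expels triflate with retention, while the low temperature and the bulk of the pivalates hold back acyl transfer.

**Step 9**
Reactants: 13 the tert-butyl (Z)-aryloxyacrylate
Product: 14 (Z)-3-[2-methoxy-3,5-bis(pivaloyloxy)phenyl]-3-(3,4,5-trimethoxyphenoxy)acrylic acid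
Conditions: CF3CO2H–CH2Cl2 (1:3), anhydrous, 0 °C to rt
Reagents that add atoms: none
Why: Acidolysis of the tert-butyl ester with loss of the tert-butyl cation as isobutene, with water excluded so that the enol ether is not hydrolysed, pivalates and methyl ethers inert, and the free ring A carbons too hindered for tert-butylation.

**Step 10**
Reactants: 14 (Z)-3-[2-methoxy-3,5-bis(pivaloyloxy)phenyl]-3-(3,4,5-trimethoxyphenoxy)acrylic acid
Product: 16 2-[2-methoxy-3,5-bis(pivaloyloxy)phenyl]-5,6,7-trimethoxychromen-4-one, via mixed trifluoroacetic anhydride 15 (not isolated)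
Conditions: (CF3CO)2O (3 equiv), CF3CO2H (cosolvent), CH2Cl2, 0 °C to rt
Reagents that add atoms: none
Why: (CF3CO)2O converts 14 into mixed anhydride 15, whose acyl carbon (as such or as the derived β-aryloxyacryloyl cation) is attacked by the ring A carbon ortho to O1, and loss of that ring proton restores aromaticity and gives the pyranone; this is an intramolecular Friedel–Crafts acylation, the closing stage of the classical flavone synthesis from β-aryloxycinnamic acids and the vinylogue of the anhydride-mediated xanthone closure of 2-aryloxybenzoic acids. Ring C closes as a six-membered ring, 6-exo-trig counted at the acyl carbon (the attacked C=O stays outside the ring, the C4a–C8a π bond lies inside it), and C4–C4a is the only skeletal bond formed. No stereocentre arises, and alkene geometry is not critical, because the acyl cation has oxocarbenium–ketene character (ArO+=C–CH=C=O) and C-protonation by CF3CO2H also lowers the C2–C3 rotation barrier, so any E isomer should drain through the Z form that can reach ring A. Site selectivity within ring A needs no control, since the two carbons ortho to O1 are related by symmetry and each is ortho to one methoxyl and para to another. Chemoselectivity is needed against attack by C6' of ring B (indenone closure) and by the 2'-methoxy oxygen (lactone closure with loss of methyl). It rests on the two pivalates that deactivate ring B, on the preference for a six- over a five-membered closure, and on a mild acid medium that does not demethylate.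

**Step 11**
Reactants: 16 2-[2-methoxy-3,5-bis(pivaloyloxy)phenyl]-5,6,7-trimethoxychromen-4-one
Product: 18 5-hydroxy-6,7-dimethoxy-2-[2-methoxy-3,5-bis(pivaloyloxy)phenyl]chromen-4-one, via dichloroboron chelate 17 (not isolated)
Conditions: BCl3 (1 M in CH2Cl2), CH2Cl2, −78 to 0 °C; then H2O
Reagents that add atoms: none
Why: Chelation-directed ether cleavage, in which BCl3 bound to the C4 carbonyl takes the peri 5-methoxy oxygen into a six-membered chelate and chloride removes its methyl, while the other methyl ethers lack a carbonyl partner and the still acylated 3'-oxygen cannot place a boron aryloxide next to the 2'-methoxyl.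

**Step 12**
Reactants: 18 5-hydroxy-6,7-dimethoxy-2-[2-methoxy-3,5-bis(pivaloyloxy)phenyl]chromen-4-one
Product: 19 2-(3,5-dihydroxy-2-methoxyphenyl)-5-hydroxy-6,7-dimethoxychromen-4-one (target)
Conditions: K2CO3, MeOH, N2, rt; then 1 M HCl
Reagents that add atoms: none
Why: Base-mediated transesterification of aryl esters (aryloxide leaving groups), to which the flavone core and the methyl ethers are inert, run under nitrogen because the 2'-methoxy-5'-hydroxy pattern is oxidisable in base.

**Compound list**
1 | 2,4-bis(benzyloxy)benzaldehyde | O=Cc1ccc(OCc2ccccc2)cc1OCc1ccccc1 | starting material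
2 | 2,4-bis(benzyloxy)phenyl formate | O=COc1ccc(OCc2ccccc2)cc1OCc1ccccc1 | intermediate
3 | 2,4-bis(benzyloxy)phenol | Oc1ccc(OCc2ccccc2)cc1OCc1ccccc1 | intermediate
4 | 3,5-bis(benzyloxy)-2-hydroxybenzaldehyde | O=Cc1cc(OCc2ccccc2)cc(OCc2ccccc2)c1O | intermediate
5 | 3,5-bis(benzyloxy)-2-methoxybenzaldehyde | COc1c(C=O)cc(OCc2ccccc2)cc1OCc1ccccc1 | intermediate
6 | 3,5-dihydroxy-2-methoxybenzaldehyde | COc1c(O)cc(O)cc1C=O | intermediate
7 | pivaloyl chloride | CC(C)(C)C(Cl)=O | starting material
8 | 2-methoxy-3,5-bis(pivaloyloxy)benzaldehyde | COc1c(C=O)cc(OC(=O)C(C)(C)C)cc1OC(=O)C(C)(C)C | intermediate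
9 | tert-butyl diazoacetate | CC(C)(C)OC(=O)C=[N+]=[N-] | starting material
10 | tert-butyl 3-[2-methoxy-3,5-bis(pivaloyloxy)phenyl]-3-oxopropanoate | COc1c(C(=O)CC(=O)OC(C)(C)C)cc(OC(=O)C(C)(C)C)cc1OC(=O)C(C)(C)C | intermediate
11 | tert-butyl (Z)-3-[2-methoxy-3,5-bis(pivaloyloxy)phenyl]-3-(trifluoromethylsulfonyloxy)acrylate | CC(C)(C)OC(=O)/C=C(\OS(=O)(=O)C(F)(F)F)c1cc(OC(=O)C(C)(C)C)cc(OC(=O)C(C)(C)C)c1OC | intermediate
12 | 3,4,5-trimethoxyphenol | COc1cc(O)cc(OC)c1OC | starting material
13 | tert-butyl (Z)-3-[2-methoxy-3,5-bis(pivaloyloxy)phenyl]-3-(3,4,5-trimethoxyphenoxy)acrylate | COc1cc(O/C(=C\C(=O)OC(C)(C)C)c2cc(OC(=O)C(C)(C)C)cc(OC(=O)C(C)(C)C)c2OC)cc(OC)c1OC | intermediate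
14 | (Z)-3-[2-methoxy-3,5-bis(pivaloyloxy)phenyl]-3-(3,4,5-trimethoxyphenoxy)acrylic acid | COc1cc(O/C(=C\C(=O)O)c2cc(OC(=O)C(C)(C)C)cc(OC(=O)C(C)(C)C)c2OC)cc(OC)c1OC | intermediate
15 | mixed anhydride of 14 with trifluoroacetic acid (Z) | COc1cc(O/C(=C\C(=O)OC(=O)C(F)(F)F)c2cc(OC(=O)C(C)(C)C)cc(OC(=O)C(C)(C)C)c2OC)cc(OC)c1OC | intermediate
16 | 2-[2-methoxy-3,5-bis(pivaloyloxy)phenyl]-5,6,7-trimethoxychromen-4-one | COc1cc2oc(-c3cc(OC(=O)C(C)(C)C)cc(OC(=O)C(C)(C)C)c3OC)cc(=O)c2c(OC)c1OC | intermediate
17 | 5-(dichloroboryloxy)-6,7-dimethoxy-2-[2-methoxy-3,5-bis(pivaloyloxy)phenyl]chromen-4-one (boron also bound to the C4 carbonyl oxygen) | COc1cc2oc(-c3cc(OC(=O)C(C)(C)C)cc(OC(=O)C(C)(C)C)c3OC)cc(=O)c2c(OB(Cl)Cl)c1OC | intermediate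
18 | 5-hydroxy-6,7-dimethoxy-2-[2-methoxy-3,5-bis(pivaloyloxy)phenyl]chromen-4-one | COc1cc2oc(-c3cc(OC(=O)C(C)(C)C)cc(OC(=O)C(C)(C)C)c3OC)cc(=O)c2c(O)c1OC | intermediate
19 | 2-(3,5-dihydroxy-2-methoxyphenyl)-5-hydroxy-6,7-dimethoxychromen-4-one (CNP0177690.0) | COc1cc2oc(-c3cc(O)cc(O)c3OC)cc(=O)c2c(O)c1OC | target

**Totals**
- Total step count: 12
- Longest linear sequence: 12 steps (1 to 19)

**Steps most likely to fail**

Risk 1, step 10.
- What may go wrong: the acyl donor is a vinylogous carbonate and may be too weak an electrophile. Closure could then stall while acid-induced decarboxylation, trifluoroacetylation of ring A or closure towards ring B gains ground.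
- Fallback (sets out from 8, comes back at 16): the C4–C4a bond is bought instead of made. Aldehyde 8 is oxidised under Pinnick conditions (NaClO2, NaH2PO4, 2-methyl-2-butene, t-BuOH–H2O) to 2-methoxy-3,5-bis(pivaloyloxy)benzoic acid F1. (COCl)2 and catalytic DMF in CH2Cl2 convert this into 2-methoxy-3,5-bis(pivaloyloxy)benzoyl chloride F2. Commercial 1-(6-hydroxy-2,3,4-trimethoxyphenyl)ethanone (CC(=O)c1c(O)cc(OC)c(OC)c1OC) is doubly deprotonated with LiN(SiMe3)2 in THF at −78 °C and C-aroylated with the acid chloride, a shortened Baker–Venkataraman sequence. This gives 1-(6-hydroxy-2,3,4-trimethoxyphenyl)-3-[2-methoxy-3,5-bis(pivaloyloxy)phenyl]propane-1,3-dione F3. Cyclodehydration with catalytic TsOH in warm toluene closes O1–C2 and delivers 16.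

Risk 2, step 8.
- What may go wrong: the phenoxide may attack the sulfur of the triflate (detriflylation back to the keto ester) or a pivalate carbonyl (acyl transfer) instead of the β-carbon.
- Fallback (sets out from 11, comes back at 13): substitution is replaced by elimination followed by addition. LiN(SiMe3)2 in THF at −78 °C removes the vinylic hydrogen anti to the triflate and gives tert-butyl 3-[2-methoxy-3,5-bis(pivaloyloxy)phenyl]prop-2-ynoate F4. Neutral phenol 12 is then added across the triple bond by oxa-Michael addition with only a catalytic amount of Cs2CO3 in DMF at moderate temperature, the classical phenol–arylpropiolate addition. No sulfonate is left to be attacked, and the standing phenoxide concentration stays low. Either alkene isomer of 13 can be carried on, because step 10 funnels both.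

Risk 3, step 6.
- What may go wrong: aryl migration may compete with hydride migration in the diazonium alkoxide, or the diazo ester may add sluggishly to the ortho-substituted aromatic aldehyde.
- Fallback (sets out from 8, comes back at 10): a Reformatsky addition of tert-butyl bromoacetate and Zn in THF, which tolerates aryl esters, gives racemic tert-butyl 3-hydroxy-3-[2-methoxy-3,5-bis(pivaloyloxy)phenyl]propanoate F5. Dess–Martin oxidation in CH2Cl2 converts this into keto ester 10.

**Further compounds**
F1 | step 10 | 2-methoxy-3,5-bis(pivaloyloxy)benzoic acid | COc1c(C(=O)O)cc(OC(=O)C(C)(C)C)cc1OC(=O)C(C)(C)C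
F2 | step 10 | 2-methoxy-3,5-bis(pivaloyloxy)benzoyl chloride | COc1c(C(=O)Cl)cc(OC(=O)C(C)(C)C)cc1OC(=O)C(C)(C)C
F3 | step 10 | 1-(6-hydroxy-2,3,4-trimethoxyphenyl)-3-[2-methoxy-3,5-bis(pivaloyloxy)phenyl]propane-1,3-dione | COc1cc(O)c(C(=O)CC(=O)c2cc(OC(=O)C(C)(C)C)cc(OC(=O)C(C)(C)C)c2OC)c(OC)c1OC
F4 | step 8 | tert-butyl 3-[2-methoxy-3,5-bis(pivaloyloxy)phenyl]prop-2-ynoate | COc1c(C#CC(=O)OC(C)(C)C)cc(OC(=O)C(C)(C)C)cc1OC(=O)C(C)(C)C
F5 | step 6 | tert-butyl 3-hydroxy-3-[2-methoxy-3,5-bis(pivaloyloxy)phenyl]propanoate (racemic) | COc1c(C(O)CC(=O)OC(C)(C)C)cc(OC(=O)C(C)(C)C)cc1OC(=O)C(C)(C)C
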